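**Retrosynthetic overview**

1. Licoriphenone 19 comes from its 2'-O-triisopropylsilyl ether 18 by fluoride desilylation in the last step.
2. Ring A of 18 is a 4-acylresorcinol (ketone carbon on C1, OH on C2 and C4, H on C3, C5 and C6). This is the pattern a 1,3-dioxygenated ketene acetal diene gives with a terminal acetylenic ketone, so ring A is cut at C1–C2 and C5–C6 into ynone 12 and diene 16.
3. Ynone 12 comes from arylacetaldehyde 9 (ethynyl Grignard addition, oxidation), and 9 from benzaldehyde 7 by a one-carbon Wittig homologation.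
4. Ring B is bought as 3,5-dimethoxyphenol: silylation, lithiation/prenylation at C4 between the two methoxy groups, and formylation at C2 complete its substitution. Diene 16 comes from methyl acetoacetate in two steps.
5. Ring order: ring B is present from the start; ring A is the only ring built, in step 10.

Key step: step 10

Remark: ring A is the 2,4-dihydroxyphenyl ketone ring and ring B the benzyl ring (C1' carries the CH2, C2' the OH, C4' and C6' the OMe groups, C5' the prenyl group). The target has no stereocentre, and enol ether 8 is used as its E/Z mixture.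

**Route**

Step 1
Reactants: 1 3,5-dimethoxyphenol
Product: 2 (3,5-dimethoxyphenoxy)triisopropylsilane
Conditions: TIPSCl, imidazole, DMF, rt
Reagents that add atoms: triisopropylsilyl chloride, CC(C)[Si](Cl)(C(C)C)C(C)C
Why: Standard phenol silylation; the bulky silyl ether masks the acidic OH for the lithiation and shields both positions ortho to it.

Step 2
Reactants: 2 (3,5-dimethoxyphenoxy)triisopropylsilane; 3 prenyl bromide (1-bromo-3-methylbut-2-ene)
Product: 5 [3,5-dimethoxy-4-(3-methylbut-2-enyl)phenoxy]triisopropylsilane, via aryllithium 4 (not isolated)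
Conditions: n-BuLi, THF, 0 °C → rt; then CuI (10 mol %), 3, −78 °C → rt
Reagents that add atoms: none
Why: Directed ortho-metalation removes the hydrogen at C4 between the two coordinating methoxy groups (the hindered silyloxy group is a poor director), and the aryl nucleophile should displace bromide at the primary carbon of prenyl bromide.

Step 3
Reactants: 5 [3,5-dimethoxy-4-(3-methylbut-2-enyl)phenoxy]triisopropylsilane
Product: 7 2,4-dimethoxy-3-(3-methylbut-2-enyl)-6-(triisopropylsilyloxy)benzaldehyde, via iminium chloride 6 (not isolated)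
Conditions: POCl3, DMF, 0 °C → rt; then aq NaOAc, rt
Reagents that add atoms: N,N-dimethylformamide, CN(C)C=O; water, O
Why: Vilsmeier–Haack formylation at the only free ring positions, which are equivalent by symmetry and activated ortho/para by three oxygen substituents, followed by hydrolysis of the iminium salt in aqueous acetate.

Step 4
Reactants: 7 2,4-dimethoxy-3-(3-methylbut-2-enyl)-6-(triisopropylsilyloxy)benzaldehyde
Product: 8 [2-(2-methoxyethenyl)-3,5-dimethoxy-4-(3-methylbut-2-enyl)phenoxy]triisopropylsilane (E/Z mixture)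
Conditions: MeOCH2PPh3Cl, NaN(SiMe3)2, THF, 0 °C → rt
Reagents that add atoms: (methoxymethyl)triphenylphosphonium chloride, COC[P+](c1ccccc1)(c1ccccc1)c1ccccc1.[Cl-]
Why: Wittig reaction of a non-enolizable aldehyde with methoxymethylenetriphenylphosphorane should give the enol ether, whose double-bond geometry does not matter.

Step 5
Reactants: 8 [2-(2-methoxyethenyl)-3,5-dimethoxy-4-(3-methylbut-2-enyl)phenoxy]triisopropylsilane
Product: 9 2-[2,4-dimethoxy-3-(3-methylbut-2-enyl)-6-(triisopropylsilyloxy)phenyl]acetaldehyde
Conditions: 2 M aq HCl, THF, rt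
Reagents that add atoms: water, O
Why: Acid-catalysed enol ether hydrolysis (protonation at the carbon next to the ring, water addition to the oxocarbenium ion, loss of methanol) under dilute acid that should leave the trisubstituted prenyl olefin and the aryl silyl ether intact.

Step 6
Reactants: 9 2-[2,4-dimethoxy-3-(3-methylbut-2-enyl)-6-(triisopropylsilyloxy)phenyl]acetaldehyde; 10 ethynylmagnesium bromide
Product: 11 1-[2,4-dimethoxy-3-(3-methylbut-2-enyl)-6-(triisopropylsilyloxy)phenyl]but-3-yn-2-ol (racemic)
Conditions: HC≡CMgBr, THF, −78 → 0 °C; aq NH4Cl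
Reagents that add atoms: none
Why: Grignard 1,2-addition of a weakly basic acetylide to the aldehyde at low temperature, where addition should outrun enolization; the new carbinol centre is racemic and is removed in step 7.

Step 7
Reactants: 11 1-[2,4-dimethoxy-3-(3-methylbut-2-enyl)-6-(triisopropylsilyloxy)phenyl]but-3-yn-2-ol
Product: 12 1-[2,4-dimethoxy-3-(3-methylbut-2-enyl)-6-(triisopropylsilyloxy)phenyl]but-3-yn-2-one
Conditions: Dess–Martin periodinane, CH2Cl2, 0 °C → rt
Reagents that add atoms: none
Why: Dess–Martin oxidation of a secondary propargylic alcohol under near-neutral conditions that do not touch the prenyl olefin, the terminal alkyne or the silyl ether.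

Step 8
Reactants: 13 methyl acetoacetate
Product: 14 methyl 3-(trimethylsilyloxy)but-2-enoate
Conditions: Me3SiCl, Et3N, hexane, rt
Reagents that add atoms: chlorotrimethylsilane, C[Si](C)(C)Cl
Why: O-silylation of the enol form of a β-keto ester (silyl enol ether formation).

Step 9
Reactants: 14 methyl 3-(trimethylsilyloxy)but-2-enoate
Product: 16 1-methoxy-1,3-bis(trimethylsilyloxy)buta-1,3-diene, via lithium dienolate 15 (not isolated)
Conditions: LiN(i-Pr)2, THF, −78 °C; then Me3SiCl, −78 → 0 °C
Reagents that add atoms: chlorotrimethylsilane, C[Si](C)(C)Cl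
Why: γ-Deprotonation of the vinylogous ester gives the extended dienolate, which the silyl chloride traps on oxygen to give the ketene acetal diene.

Step 10
Reactants: 12 1-[2,4-dimethoxy-3-(3-methylbut-2-enyl)-6-(triisopropylsilyloxy)phenyl]but-3-yn-2-one; 16 1-methoxy-1,3-bis(trimethylsilyloxy)buta-1,3-diene
Product: 18 1-(2,4-dihydroxyphenyl)-2-[2,4-dimethoxy-3-(3-methylbut-2-enyl)-6-(triisopropylsilyloxy)phenyl]ethanone (licoriphenone 2'-O-triisopropylsilyl ether), via cycloadduct 17 (not isolated)
Conditions: 16 (2.5 equiv), PhMe, 0 °C → rt; then 0.5 M aq HCl, THF, 0 °C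
Reagents that add atoms: none
Why: The electron-rich diene 16 adds to the electron-poor terminal ynone 12 in an asynchronous intermolecular [4+2] cycloaddition: the nucleophilic CH2 terminus of 16 bonds to the alkyne β-carbon and the ketene acetal carbon closes onto the α-carbon, so the six-membered ring A is formed from a four-carbon and a two-carbon component as the cyclohexa-1,4-diene 17, with new C1–C2 and C5–C6 bonds. The closest known reaction type is the Diels–Alder/aromatization of 1,1,3-trioxygenated butadienes with acetylenic ketones and esters, which gives resorcinol carbonyl compounds. Dilute acid should then hydrolyse the mixed silyl methyl ketal (or complete loss of methanol across the ring) and the silyl enol ether, and tautomerization of the resulting dienone aromatizes ring A with free OH groups at C2 and C4. The ketal carbon of 17 is a transient racemic stereocentre that disappears on aromatization, so no stereocontrol is needed. The selectivity required is regiochemical, and it is secured by the match of the largest diene coefficient at the CH2 terminus with the unsubstituted, most electrophilic β-carbon of the ynone, which places the two oxygens ortho and para to the ketone. The neutral low-temperature cycloaddition should spare the prenyl olefin and the enolizable benzylic CH2, and the dilute acid work-up is too mild to cleave the aryl triisopropylsilyl ether.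

Step 11
Reactants: 18 licoriphenone 2'-O-triisopropylsilyl ether
Product: 19 licoriphenone, 1-(2,4-dihydroxyphenyl)-2-[6-hydroxy-2,4-dimethoxy-3-(3-methylbut-2-enyl)phenyl]ethanone
Conditions: Bu4NF, AcOH, THF, 0 °C
Reagents that add atoms: none
Why: Fluoride cleavage of the aryl silyl ether, driven by Si–F bond formation; the acetic acid buffer keeps the freed phenol protonated so that it should not close onto the neighbouring ketone.

**Compound list**

1 | 3,5-dimethoxyphenol | COc1cc(O)cc(OC)c1 | starting material
2 | (3,5-dimethoxyphenoxy)triisopropylsilane | COc1cc(OC)cc(O[Si](C(C)C)(C(C)C)C(C)C)c1 | intermediate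
3 | prenyl bromide (1-bromo-3-methylbut-2-ene) | CC(C)=CCBr | starting material
4 | [2,6-dimethoxy-4-(triisopropylsilyloxy)phenyl]lithium (not isolated) | [Li]c1c(OC)cc(O[Si](C(C)C)(C(C)C)C(C)C)cc1OC | intermediate
5 | [3,5-dimethoxy-4-(3-methylbut-2-enyl)phenoxy]triisopropylsilane | COc1cc(O[Si](C(C)C)(C(C)C)C(C)C)cc(OC)c1CC=C(C)C | intermediate
6 | N-{[2,4-dimethoxy-3-(3-methylbut-2-enyl)-6-(triisopropylsilyloxy)phenyl]methylidene}-N-methylmethanaminium chloride (not isolated) | C[N+](C)=Cc1c(O[Si](C(C)C)(C(C)C)C(C)C)cc(OC)c(CC=C(C)C)c1OC.[Cl-] | intermediate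
7 | 2,4-dimethoxy-3-(3-methylbut-2-enyl)-6-(triisopropylsilyloxy)benzaldehyde | O=Cc1c(O[Si](C(C)C)(C(C)C)C(C)C)cc(OC)c(CC=C(C)C)c1OC | intermediate
8 | [2-(2-methoxyethenyl)-3,5-dimethoxy-4-(3-methylbut-2-enyl)phenoxy]triisopropylsilane (E/Z mixture) | COC=Cc1c(O[Si](C(C)C)(C(C)C)C(C)C)cc(OC)c(CC=C(C)C)c1OC | intermediate
9 | 2-[2,4-dimethoxy-3-(3-methylbut-2-enyl)-6-(triisopropylsilyloxy)phenyl]acetaldehyde | O=CCc1c(O[Si](C(C)C)(C(C)C)C(C)C)cc(OC)c(CC=C(C)C)c1OC | intermediate
10 | ethynylmagnesium bromide | C#C[Mg]Br | starting material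
11 | 1-[2,4-dimethoxy-3-(3-methylbut-2-enyl)-6-(triisopropylsilyloxy)phenyl]but-3-yn-2-ol (racemic) | C#CC(O)Cc1c(O[Si](C(C)C)(C(C)C)C(C)C)cc(OC)c(CC=C(C)C)c1OC | intermediate
12 | 1-[2,4-dimethoxy-3-(3-methylbut-2-enyl)-6-(triisopropylsilyloxy)phenyl]but-3-yn-2-one | C#CC(=O)Cc1c(O[Si](C(C)C)(C(C)C)C(C)C)cc(OC)c(CC=C(C)C)c1OC | intermediate
13 | methyl acetoacetate | COC(=O)CC(C)=O | starting material
14 | methyl 3-(trimethylsilyloxy)but-2-enoate | COC(=O)C=C(C)O[Si](C)(C)C | intermediate
15 | lithium 1-methoxy-3-(trimethylsilyloxy)buta-1,3-dien-1-olate (not isolated) | COC(O[Li])=CC(=C)O[Si](C)(C)C | intermediate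
16 | 1-methoxy-1,3-bis(trimethylsilyloxy)buta-1,3-diene | COC(O[Si](C)(C)C)=CC(=C)O[Si](C)(C)C | intermediate
17 | 2-[2,4-dimethoxy-3-(3-methylbut-2-enyl)-6-(triisopropylsilyloxy)phenyl]-1-[6-methoxy-4,6-bis(trimethylsilyloxy)cyclohexa-1,4-dien-1-yl]ethanone (racemic, not isolated) | COC1(O[Si](C)(C)C)C=C(O[Si](C)(C)C)CC=C1C(=O)Cc1c(O[Si](C(C)C)(C(C)C)C(C)C)cc(OC)c(CC=C(C)C)c1OC | intermediate
18 | licoriphenone 2'-O-triisopropylsilyl ether | COc1cc(O[Si](C(C)C)(C(C)C)C(C)C)c(CC(=O)c2ccc(O)cc2O)c(OC)c1CC=C(C)C | intermediate
19 | licoriphenone | COc1cc(O)c(CC(=O)c2ccc(O)cc2O)c(OC)c1CC=C(C)C | target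

**Step count**

Total: 11 steps. Longest linear sequence: 9 steps (steps 1–7, 10 and 11); steps 8 and 9 make the diene in a side branch.

**Steps most likely to fail**

1. Step 10. The diene may transfer a silyl group to the enolizable ynone, or add in a Michael sense without closing the ring. Aromatization may also proceed by loss of silanol instead of methanol, which would leave a methyl ether at C2 of ring A. The fallback abandons the ring construction and attaches a bought ring A to aldehyde 9, coming back at 18. 4-Bromoresorcinol is protected with MOMCl and i-Pr2NEt in CH2Cl2 to give 1-bromo-2,4-bis(methoxymethoxy)benzene F1, and magnesium insertion in THF should give [2,4-bis(methoxymethoxy)phenyl]magnesium bromide F2. Addition of this reagent to 9 at −78 °C should give 1-[2,4-bis(methoxymethoxy)phenyl]-2-[2,4-dimethoxy-3-(3-methylbut-2-enyl)-6-(triisopropylsilyloxy)phenyl]ethanol F3, and Dess–Martin oxidation should give the corresponding ketone, the bis-MOM deoxybenzoin F4. HCl in MeOH at rt should remove both MOM groups while the aryl triisopropylsilyl ether stays, giving 18.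

2. Step 5. Under aqueous acid the prenyl olefin may add HCl or water, the silyl ether may be lost, and the electron-rich arylacetaldehyde may self-condense. The fallback avoids acid, sets out from 7 and returns at 9. Methylenation of 7 with Ph3P=CH2 (from MePPh3Br and NaN(SiMe3)2) should give the styrene [2-ethenyl-3,5-dimethoxy-4-(3-methylbut-2-enyl)phenoxy]triisopropylsilane F5. 9-Borabicyclo[3.3.1]nonane in THF should hydroborate the terminal vinyl group in preference to the trisubstituted prenyl olefin, giving the B-(2-arylethyl)-9-borabicyclo[3.3.1]nonane F6. Oxidation with NaBO3·4H2O should give 2-[2,4-dimethoxy-3-(3-methylbut-2-enyl)-6-(triisopropylsilyloxy)phenyl]ethanol F7, and Dess–Martin oxidation should give 9.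

3. Step 3. The HCl released under Vilsmeier conditions may add to the prenyl olefin or cleave the silyl ether, and substitution next to the bulky silyloxy group may be slow. The fallback uses the free phenol as the directing group, sets out from 5 and returns at 7. Bu4NF in THF should give 3,5-dimethoxy-4-(3-methylbut-2-enyl)phenol F8. Ortho-formylation of its magnesium phenoxide (MgCl2, Et3N, paraformaldehyde, MeCN, reflux) should give 6-hydroxy-2,4-dimethoxy-3-(3-methylbut-2-enyl)benzaldehyde F9. Re-silylation with TIPSOTf and 2,6-lutidine in CH2Cl2 should give 7.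

**Further compounds**

F1 | step 10 | 1-bromo-2,4-bis(methoxymethoxy)benzene | COCOc1ccc(Br)c(OCOC)c1
F2 | step 10 | [2,4-bis(methoxymethoxy)phenyl]magnesium bromide | COCOc1ccc([Mg]Br)c(OCOC)c1
F3 | step 10 | 1-[2,4-bis(methoxymethoxy)phenyl]-2-[2,4-dimethoxy-3-(3-methylbut-2-enyl)-6-(triisopropylsilyloxy)phenyl]ethanol (racemic) | COCOc1ccc(C(O)Cc2c(O[Si](C(C)C)(C(C)C)C(C)C)cc(OC)c(CC=C(C)C)c2OC)c(OCOC)c1
F4 | step 10 | 1-[2,4-bis(methoxymethoxy)phenyl]-2-[2,4-dimethoxy-3-(3-methylbut-2-enyl)-6-(triisopropylsilyloxy)phenyl]ethanone | COCOc1ccc(C(=O)Cc2c(O[Si](C(C)C)(C(C)C)C(C)C)cc(OC)c(CC=C(C)C)c2OC)c(OCOC)c1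
F5 | step 5 | [2-ethenyl-3,5-dimethoxy-4-(3-methylbut-2-enyl)phenoxy]triisopropylsilane | C=Cc1c(O[Si](C(C)C)(C(C)C)C(C)C)cc(OC)c(CC=C(C)C)c1OC
F6 | step 5 | 9-{2-[2,4-dimethoxy-3-(3-methylbut-2-enyl)-6-(triisopropylsilyloxy)phenyl]ethyl}-9-borabicyclo[3.3.1]nonane | C(Cc1c(O[Si](C(C)C)(C(C)C)C(C)C)cc(OC)c(CC=C(C)C)c1OC)B1C2CCCC1CCC2
F7 | step 5 | 2-[2,4-dimethoxy-3-(3-methylbut-2-enyl)-6-(triisopropylsilyloxy)phenyl]ethanol | OCCc1c(O[Si](C(C)C)(C(C)C)C(C)C)cc(OC)c(CC=C(C)C)c1OC
F8 | step 3 | 3,5-dimethoxy-4-(3-methylbut-2-enyl)phenol | COc1cc(O)cc(OC)c1CC=C(C)C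
F9 | step 3 | 6-hydroxy-2,4-dimethoxy-3-(3-methylbut-2-enyl)benzaldehyde | O=Cc1c(O)cc(OC)c(CC=C(C)C)c1OC
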